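What was left in the elm run at 8.00 min was mostly right-handed substrate, 24.4% of the two substrates charged together, beside 0.7% of left-handed substrate.

| setting | elm | flask |
|---|---|---|
| left-handed substrate | 0.015 M | 0.015 M |
| right-handed substrate | 0.015 M | 0.015 M |
| coupling partner | 1.5 equiv | 1.50 equiv |
| free catalyst | 1.8 mol% | 1.2 mol% |
| added ligand | 0.53 mM | 0.53 mM |
| remark | run made earlier |  |
| time |  | 40 min |

elm run (percent of the left-handed substrate and right-handed substrate together charged)

| time / min | left-handed substrate / % | right-handed substrate / % | left-handed product / % |
|---|---|---|---|
| 1.00 | 5.3 | 32.4 | 45.2 |
| 3.00 | 2.2 | 26.8 | 48.4 |
| 5.00 | 1.5 | 25.1 | 48.7 |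
| 8.00 | 0.7 | 24.4 | 48.9 |

(scatter of a reading: 0.3 percentage points)

- free catalyst is single-handed; left-handed substrate and right-handed substrate are mirror images of each other, charged as a racemate, each of them at the stated concentration
- the numbers in the tables scatter by 0.3 percentage points (one standard deviation)
- an excess is the difference of the two amounts in percent of their sum
- an excess is below zero if the other one leads
- no earlier run changes the charge of free catalyst; that part of a forecast is a guess

- part of the left-handed substrate and right-handed substrate charged together that has reacted at 40 min
- excess of left-handed product over right-handed product in the product at 40 min
- excess of right-handed substrate over left-handed substrate among what is left of the two at 40 min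

I worked with the fraction of each substrate left, not the fraction made. At 1.00 min in the elm run, the left-handed substrate kept 10.6% of its charge and the right-handed substrate 64.8%. From these I read 5.17 as the selectivity factor: the logarithm of the left-handed fraction left over the logarithm of the right-handed fraction left. The reading at 3.00 min gave 5.01. I assumed both substrates met the same catalyst and partner, so that the loading cancels in this ratio.

The elm readings formed a ladder. The left-handed substrate came first, with a half-life of about 0.309 min over the first reading, and the right-handed substrate followed more slowly, at 1.60 min. Next came the coupling partner, the limiting reagent, whose charge covers 75.0% of the substrates; the elm run had consumed 74.9% by 8.00 min. The flask has 0.667 of the elm loading. If rate followed loading, which is a guess, 8.00 min would stretch to 12.0 min, shorter than 40 min.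

So I expected the flask to stop at 75.0%, with the two fractions left summing to 0.500. Substituting the selectivity factor gave 2.23% of the left-handed charge left and 47.8% of the right-handed, hence a product excess of 30.4% and a substrate excess of 91.1%. The forecast gave 75%, 30.3% and 91%, with ranges 72% to 75.6%, 27% to 33.5% and 80% to 95%, reasoning “Even so, 40 min is ample”.

The flask gave 74.9% reacted, a product excess of 30.9% and a substrate excess of 92.0%.

    coupling partner + free catalyst + left-handed substrate → free catalyst + left-handed product (k = 59000 M⁻² s⁻¹)
    coupling partner + free catalyst + right-handed substrate → free catalyst + right-handed product (k = 11000 M⁻² s⁻¹)
    free catalyst + added ligand ⇌ idle complex, settled at all times (K = 6100 M⁻¹)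
    coupling partner + free catalyst → spent catalyst (k = 0.560 M⁻¹ s⁻¹)

At 40.0 min, the flask held 0% of its coupling partner charge, less than the 48% of its right-handed substrate charge still there. That right-handed fraction, raised to the selectivity factor read from the elm run, gave 2.30% of the left-handed charge, and the flask held 2.0% of that charge. A neighbour flask charged with 0.900 equiv of coupling partner ended with 0% of it and 30% of its left-handed charge. The same factor, applied backwards, gave 79.2% of the right-handed charge, and that neighbour held 80% of that charge.

(The data were computed with constants of no real substance; the scatter is artificial.)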